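Target carbons C3 to C8 (chain numbered from the enoic acid carbon C1) are folded into a carbocycle by an imaginary C3–C8 bond, which turns the trisubstituted oxirane into the epoxide of (R)-3,5-dimethylcyclohex-2-enone. The key step exploits two features: C3 and C6 are cis on the oxirane ring, and the C7 methyl sits 1,3 to the quaternary oxirane carbon C5. Alkaline hydrogen peroxide therefore forms both oxirane C–O bonds (at C4 and C5) in one operation, on the ring face opposite that methyl. The carbocycle is later cut between C3 and C8 into a methyl ketone and an aldehyde, which take up C1–C2 and a separately made C9–C13 diol ester by two olefinations.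

Key step: step 6

Remark: chain positions run from C1 (enoic acid carbon) to C13 (carbon bearing CH2OH); centres that form as mixtures and are erased later (spiro carbon of 2, C2 of 3 and 4, carbinol carbons of 11 and 12) are drawn without configuration.

Step 1
Reactants: 1 (R)-(+)-pulegone
Product: 2 (6R)-2,2,6-trimethyl-1-oxaspiro[2.5]octan-4-one
Conditions: 30% H2O2, LiOH (0.2 equiv), MeOH, 0 °C to rt
Reagents that add atoms: hydrogen peroxide, OO
Why: Weitz–Scheffer nucleophilic epoxidation of the electron-poor tetrasubstituted enone by hydroperoxide anion leaves the remote methyl-bearing centre untouched, and the spiro carbon may form as both epimers because that centre is erased again in steps 2 and 3.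

Step 2
Reactants: 2 (6R)-2,2,6-trimethyl-1-oxaspiro[2.5]octan-4-one
Product: 3 (5R)-5-methyl-2-(phenylsulfanyl)cyclohexan-1-one
Conditions: PhSNa (1.1 equiv), THF, reflux; then H2O
Reagents that add atoms: sodium benzenethiolate, [Na+].[S-]c1ccccc1
Why: Thiolate opens the oxirane by SN2 attack at the ring carbon next to the ketone, and the tertiary alkoxide so released fragments in a retro-aldol reaction with loss of acetone, which leaves the α-sulfenyl ketone and does not touch the methyl-bearing stereocentre.

Step 3
Reactants: 3 (5R)-5-methyl-2-(phenylsulfanyl)cyclohexan-1-one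
Product: 5 (R)-5-methylcyclohex-2-en-1-one, via α-sulfinyl ketone 4 (not isolated)
Conditions: mCPBA (1.0 equiv), CH2Cl2, −78 °C; aq NaHCO3 wash; crude sulfoxide in toluene, 90 °C
Reagents that add atoms: none
Why: Chemoselective oxidation of the sulfide to the sulfoxide is followed by thermal syn-elimination of benzenesulfenic acid (sulfoxide pyrolysis), which can take a hydrogen only from C3 and therefore places the double bond between C2 and C3 without moving the stereocentre.

Step 4
Reactants: 5 (R)-5-methylcyclohex-2-en-1-one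
Product: 6 trimethyl{[(3R,5R)-3,5-dimethylcyclohex-1-en-1-yl]oxy}silane
Conditions: Me2CuLi (from MeLi and CuI), Me3SiCl, THF, −78 °C; Et3N, aq NaHCO3 work-up
Reagents that add atoms: lithium dimethylcuprate, [Li+].C[Cu-]C; chlorotrimethylsilane, C[Si](C)(C)Cl
Why: Me3SiCl-accelerated conjugate addition of the Gilman cuprate, expected anti to the C5 methyl, traps the enolate as a regiodefined silyl enol ether so that the carbonyl carbon keeps its place relative to the C5 stereocentre, and the new C3 centre is planarised again in step 5.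

Step 5
Reactants: 6 trimethyl{[(3R,5R)-3,5-dimethylcyclohex-1-en-1-yl]oxy}silane
Product: 7 (R)-3,5-dimethylcyclohex-2-en-1-one
Conditions: Pd(OAc)2 (10 mol%), O2 (1 atm), DMSO, rt
Reagents that add atoms: none
Why: Saegusa–Ito dehydrosilylation, in which the divalent palladium enolate formed at C2 can undergo β-hydride elimination only towards C3, gives the methyl-bearing enone with the carbonyl where it was, and O2 returns the zerovalent palladium to the cycle.

Step 6
Reactants: 7 (R)-3,5-dimethylcyclohex-2-en-1-one
Product: 9 (1R,4R,6R)-4,6-dimethyl-7-oxabicyclo[4.1.0]heptan-2-one, via hydroperoxy enolate 8 (not isolated)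
Conditions: 30% H2O2, NaOH (0.3 equiv), MeOH, 0 to 20 °C
Reagents that add atoms: hydrogen peroxide, OO
Why: This is a Weitz–Scheffer nucleophilic epoxidation, the reaction type by which isophorone and carvone are epoxidised: hydroperoxide anion adds in conjugate fashion to the methyl-bearing β-carbon (target C5) to give enolate 8, whose α-carbon (target C4) then attacks the proximal peroxide oxygen and expels hydroxide. The oxirane is thereby closed in a 3-exo-tet mode, cis-fused to the six-membered carbocycle that contains target C3 to C8. The new stereocentre at C5 is controlled by the ring methyl on target C7: in the half-chair with that methyl pseudo-equatorial the peroxide should enter along the axial trajectory that leads to a chair-like enolate, which is the face trans to the methyl. The second stereocentre, C4, is controlled by C5, because the tethered peroxide oxygen can reach the enolate carbon only on the face it already occupies. The step needs π-facial selectivity at the β-carbon, which the 1,3-related C7 methyl secures, while the cis arrangement of C3 and C6 on the oxirane needs no control since the ring fusion imposes it. The product oxirane should be stable to the dilute alkaline medium at this temperature, so the configuration set here is expected to persist.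

Step 7
Reactants: 9 (1R,4R,6R)-4,6-dimethyl-7-oxabicyclo[4.1.0]heptan-2-one
Product: 11 (1R,4R,6R)-3-hydroxy-4,6-dimethyl-7-oxabicyclo[4.1.0]heptan-2-one, via potassium enolate 10 (not isolated)
Conditions: KN(SiMe3)2, THF, −78 °C; 3-phenyl-2-(phenylsulfonyl)oxaziridine, −78 °C; AcOH
Reagents that add atoms: 3-phenyl-2-(phenylsulfonyl)oxaziridine, O=S(=O)(c1ccccc1)N1OC1c1ccccc1
Why: Kinetic deprotonation is possible only at the ring CH2 (the other α-carbon is the oxirane CH, whose enolate would be badly strained), and Davis oxidation of this enolate places a hydroxyl on target C8, whose configuration does not matter because this carbon becomes the aldehyde.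

Step 8
Reactants: 11 (1R,4R,6R)-3-hydroxy-4,6-dimethyl-7-oxabicyclo[4.1.0]heptan-2-one
Product: 12 (4R,6R)-2,4,6-trimethyl-7-oxabicyclo[4.1.0]heptane-2,3-diol
Conditions: MeMgCl (3 equiv), THF, −78 to −20 °C; aq NH4Cl
Reagents that add atoms: methylmagnesium chloride, C[Mg]Cl
Why: Grignard 1,2-addition to the ketone, which at low temperature should be much faster than opening of the trisubstituted oxirane, brings in the future C3 methyl after the first equivalent has deprotonated the hydroxyl, and the configuration of the tertiary carbinol is irrelevant.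

Step 9
Reactants: 12 (4R,6R)-2,4,6-trimethyl-7-oxabicyclo[4.1.0]heptane-2,3-diol
Product: 13 (2R)-3-[(2R,3R)-3-acetyl-2-methyloxiran-2-yl]-2-methylpropanal
Conditions: NaIO4 on SiO2, CH2Cl2, rt; product used at once
Reagents that add atoms: none
Why: Malaprade glycol cleavage of the vicinal diol cuts the C3–C8 bond into the methyl ketone and the aldehyde under neutral heterogeneous conditions, chosen to spare the oxirane and the epimerisable methyl-bearing centre next to the new aldehyde.

Step 10
Reactants: 14 methyl acetoacetate; 15 benzyl 2-bromoethyl ether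
Product: 17 methyl 6-(benzyloxy)-3-oxohexanoate, via acetoacetate dianion 16 (not isolated)
Conditions: NaH, THF, 0 °C; n-BuLi, 0 °C; then 15, 0 °C to rt; aq HCl
Reagents that add atoms: none
Why: γ-Alkylation of the acetoacetate dianion, whose terminal carbanion is the more basic and more nucleophilic site and should therefore be the only one to displace the primary bromide (SN2).

Step 11
Reactants: 17 methyl 6-(benzyloxy)-3-oxohexanoate
Product: 18 methyl (3R)-6-(benzyloxy)-3-hydroxyhexanoate
Conditions: H2 (50 atm), RuCl2[(R)-BINAP] (0.5 mol%), MeOH, 50 °C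
Reagents that add atoms: none
Why: Noyori asymmetric hydrogenation of the β-keto ester, in which chelation of the keto and ester oxygens to the (R)-BINAP–ruthenium centre should deliver hydrogen to the face that gives the (3R)-alcohol (target C12), as it does for simple 3-oxoalkanoates, while the benzyl ether is not hydrogenolysed by this catalyst.

Step 12
Reactants: 18 methyl (3R)-6-(benzyloxy)-3-hydroxyhexanoate
Product: 20 methyl (2R,3R)-6-(benzyloxy)-3-hydroxy-2-(hydroxymethyl)hexanoate, via dilithium dianion 19 (not isolated)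
Conditions: LiN(i-Pr)2 (2.2 equiv), THF, −78 to −20 °C; CH2O gas (from cracked paraformaldehyde), −78 °C; AcOH
Reagents that add atoms: formaldehyde, C=O
Why: Fráter–Seebach reaction of the chelated lithium alkoxide–enolate, here as an aldol addition to formaldehyde, in which the electrophile should approach the enolate face opposite the C3 side chain and so give the anti (2R,3R) diol ester (target C13 relayed from C12).

Step 13
Reactants: 20 methyl (2R,3R)-6-(benzyloxy)-3-hydroxy-2-(hydroxymethyl)hexanoate
Product: 21 methyl (2R,3R)-6-(benzyloxy)-3-[(tert-butyldimethylsilyl)oxy]-2-{[(tert-butyldimethylsilyl)oxy]methyl}hexanoate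
Conditions: t-BuMe2SiOTf (2.5 equiv), 2,6-lutidine, CH2Cl2, −78 to 0 °C
Reagents that add atoms: tert-butyldimethylsilyl trifluoromethanesulfonate, CC(C)(C)[Si](C)(C)OS(=O)(=O)C(F)(F)F
Why: The silyl triflate silylates the primary and the hindered secondary hydroxyl alike, giving ethers that withstand the ylide, hydrogenation and phosphonate steps and can later be removed by fluoride without acid.

Step 14
Reactants: 21 methyl (2R,3R)-6-(benzyloxy)-3-[(tert-butyldimethylsilyl)oxy]-2-{[(tert-butyldimethylsilyl)oxy]methyl}hexanoate
Product: 22 methyl (2R,3R)-3-[(tert-butyldimethylsilyl)oxy]-2-{[(tert-butyldimethylsilyl)oxy]methyl}-6-hydroxyhexanoate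
Conditions: H2 (1 atm), 10% Pd/C, EtOAc, rt
Reagents that add atoms: none
Why: Hydrogenolysis of the benzyl ether over palladium on carbon, to which the silyl ethers and the ester are inert in ethyl acetate.

Step 15
Reactants: 22 methyl (2R,3R)-3-[(tert-butyldimethylsilyl)oxy]-2-{[(tert-butyldimethylsilyl)oxy]methyl}-6-hydroxyhexanoate
Product: 23 methyl (2R,3R)-3-[(tert-butyldimethylsilyl)oxy]-2-{[(tert-butyldimethylsilyl)oxy]methyl}-6-iodohexanoate
Conditions: I2, PPh3, imidazole, CH2Cl2, 0 °C to rt
Reagents that add atoms: iodine, II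
Why: Appel-type iodination of the primary alcohol through its alkoxyphosphonium ion by SN2, under imidazole-buffered conditions that the silyl ethers tolerate.

Step 16
Reactants: 23 methyl (2R,3R)-3-[(tert-butyldimethylsilyl)oxy]-2-{[(tert-butyldimethylsilyl)oxy]methyl}-6-iodohexanoate
Product: 24 {(4R,5R)-4-[(tert-butyldimethylsilyl)oxy]-5-{[(tert-butyldimethylsilyl)oxy]methyl}-6-methoxy-6-oxohexyl}triphenylphosphonium iodide
Conditions: PPh3 (2 equiv), MeCN, 80 °C
Reagents that add atoms: triphenylphosphine, c1ccccc1P(c1ccccc1)c1ccccc1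
Why: SN2 quaternisation of triphenylphosphine by the unhindered primary iodide, the standard preparation of a Wittig salt.

Step 17
Reactants: 13 (2R)-3-[(2R,3R)-3-acetyl-2-methyloxiran-2-yl]-2-methylpropanal; 24 the phosphonium iodide of step 16
Product: 26 methyl (2R,3R,6Z,8R)-9-[(2R,3R)-3-acetyl-2-methyloxiran-2-yl]-3-[(tert-butyldimethylsilyl)oxy]-2-{[(tert-butyldimethylsilyl)oxy]methyl}-8-methylnon-6-enoate, via phosphonium ylide 25 (not isolated)
Conditions: 24 (1.15 equiv), NaN(SiMe3)2 (1.05 equiv), THF, −78 to 0 °C; then 13 (1.0 equiv), −78 to −20 °C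
Reagents that add atoms: none
Why: Wittig olefination with a non-stabilised ylide, which at −78 °C should react with the aldehyde far faster than with the methyl ketone and is made with less base than phosphonium salt so that neither the ester nor the epimerisable centre next to the aldehyde meets free amide; the expected Z geometry is of no consequence because the alkene is saturated next.

Step 18
Reactants: 26 the (Z)-alkene of step 17
Product: 27 methyl (2R,3R,8S)-9-[(2R,3R)-3-acetyl-2-methyloxiran-2-yl]-3-[(tert-butyldimethylsilyl)oxy]-2-{[(tert-butyldimethylsilyl)oxy]methyl}-8-methylnonanoate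
Conditions: H2 (1 atm), RhCl(PPh3)3 (10 mol%), benzene/EtOH, rt
Reagents that add atoms: none
Why: Homogeneous hydrogenation with RhCl(PPh3)3 should saturate the 1,2-disubstituted alkene and leave the ketone, oxirane, ester and silyl ethers alone; it is preferred to diimide, whose hydrazine by-product could start a Wharton transposition of the α,β-epoxy ketone, and to palladium on carbon, which can hydrogenolyse such epoxy ketones.

Step 19
Reactants: 27 the saturated epoxy methyl ketone of step 18; 28 trimethyl phosphonoacetate
Product: 30 methyl (2R,3R,8S)-3-[(tert-butyldimethylsilyl)oxy]-2-{[(tert-butyldimethylsilyl)oxy]methyl}-9-{(2R,3S)-3-[(2E)-4-methoxy-4-oxobut-2-en-2-yl]-2-methyloxiran-2-yl}-8-methylnonanoate, via sodium phosphonate carbanion 29 (not isolated)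
Conditions: 28 (1.6 equiv), NaH (1.5 equiv), THF, 0 °C; then 27, 0 °C to rt
Reagents that add atoms: none
Why: Horner–Wadsworth–Emmons olefination of the α-oxygenated, hence activated, methyl ketone is expected to place the larger oxiranyl group trans to the ester and so give the (E)-enoate, with any minor Z isomer removed by chromatography, and the phosphonate carbanion is too weakly basic to disturb the ester-bearing stereocentre.

Step 20
Reactants: 30 the fully protected enoate of step 19
Product: 31 methyl (2R,3R,8S)-3-hydroxy-2-(hydroxymethyl)-9-{(2R,3S)-3-[(2E)-4-methoxy-4-oxobut-2-en-2-yl]-2-methyloxiran-2-yl}-8-methylnonanoate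
Conditions: Bu4NF, AcOH (1:1, excess), THF, 0 °C to rt
Reagents that add atoms: none
Why: Fluoride-induced cleavage of both silyl ethers, buffered with acetic acid so that no free alkoxide can trigger retro-aldol or β-elimination at the β-hydroxy ester and no acid strong enough to open the trisubstituted oxirane is present.

Step 21
Reactants: 31 the diol dimethyl ester of step 20
Product: 32 (2E)-3-{(2S,3R)-3-[(2S,7R,8R)-8-carboxy-7,9-dihydroxy-2-methylnonyl]-3-methyloxiran-2-yl}but-2-enoic acid
Conditions: LiOH, THF/MeOH/H2O, 0 °C to rt; then cold aq HCl to pH 3–4, immediate extraction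
Reagents that add atoms: lithium hydroxide (aqueous), [Li+].[OH-]
Why: Saponification of both methyl esters by acyl–oxygen cleavage should be faster than hydroxide attack on the hindered trisubstituted oxirane and, once each carboxylate has formed, leaves the α-centre C13 configurationally safe, after which brief cold acidification liberates the diacid.

Compound list
1 | (R)-(+)-pulegone, (5R)-5-methyl-2-(propan-2-ylidene)cyclohexan-1-one | C[C@@H]1CCC(=C(C)C)C(=O)C1 | starting material
2 | (6R)-2,2,6-trimethyl-1-oxaspiro[2.5]octan-4-one (pulegone oxide, both spiro epimers) | C[C@@H]1CCC2(OC2(C)C)C(=O)C1 | intermediate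
3 | (5R)-5-methyl-2-(phenylsulfanyl)cyclohexan-1-one (both C2 epimers) | C[C@@H]1CCC(Sc2ccccc2)C(=O)C1 | intermediate
4 | (5R)-5-methyl-2-(phenylsulfinyl)cyclohexan-1-one (diastereomer mixture) | C[C@@H]1CCC(S(=O)c2ccccc2)C(=O)C1 | intermediate
5 | (R)-5-methylcyclohex-2-en-1-one | C[C@@H]1CC=CC(=O)C1 | intermediate
6 | trimethyl{[(3R,5R)-3,5-dimethylcyclohex-1-en-1-yl]oxy}silane (methyls trans) | C[C@@H]1C[C@@H](C)C=C(O[Si](C)(C)C)C1 | intermediate
7 | (R)-3,5-dimethylcyclohex-2-en-1-one | C[C@@H]1CC(C)=CC(=O)C1 | intermediate
8 | sodium enolate of 3-hydroperoxy-3,5-dimethylcyclohexanone, hydroperoxy group trans to the C5 methyl | [Na+].OO[C@]1(C)C[C@@H](C)CC([O-])=C1 | intermediate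
9 | (1R,4R,6R)-4,6-dimethyl-7-oxabicyclo[4.1.0]heptan-2-one (oxirane trans to the C4 methyl) | O=C2[C@@H]1O[C@]1(C)C[C@@H](C)C2 | intermediate
10 | potassium enolate of 9 (enolate double bond C2=C3) | [K+].[O-]C2[C@@H]1O[C@]1(C)C[C@@H](C)C=2 | intermediate
11 | (1R,4R,6R)-3-hydroxy-4,6-dimethyl-7-oxabicyclo[4.1.0]heptan-2-one (both C3 epimers) | O=C2[C@@H]1O[C@]1(C)C[C@@H](C)C2O | intermediate
12 | (4R,6R)-2,4,6-trimethyl-7-oxabicyclo[4.1.0]heptane-2,3-diol (oxirane as in 9, C2 and C3 as mixtures) | CC2(O)[C@@H]1O[C@]1(C)C[C@@H](C)C2O | intermediate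
13 | (2R)-3-[(2R,3R)-3-acetyl-2-methyloxiran-2-yl]-2-methylpropanal | CC(=O)[C@@H]1O[C@]1(C)C[C@@H](C)C=O | intermediate
14 | methyl acetoacetate | COC(=O)CC(C)=O | starting material
15 | benzyl 2-bromoethyl ether | BrCCOCc1ccccc1 | starting material
16 | sodium lithium dianion of methyl acetoacetate | [Na+].[Li+].COC([O-])=CC([O-])=C | intermediate
17 | methyl 6-(benzyloxy)-3-oxohexanoate | COC(=O)CC(=O)CCCOCc1ccccc1 | intermediate
18 | methyl (3R)-6-(benzyloxy)-3-hydroxyhexanoate | c1ccccc1COCCC[C@@H](O)CC(=O)OC | intermediate
19 | dilithium alkoxide enolate of 18 | [Li+].[Li+].c1ccccc1COCCC[C@@H]([O-])C=C([O-])OC | intermediate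
20 | methyl (2R,3R)-6-(benzyloxy)-3-hydroxy-2-(hydroxymethyl)hexanoate | c1ccccc1COCCC[C@@H](O)[C@@H](CO)C(=O)OC | intermediate
21 | methyl (2R,3R)-6-(benzyloxy)-3-[(tert-butyldimethylsilyl)oxy]-2-{[(tert-butyldimethylsilyl)oxy]methyl}hexanoate | c1ccccc1COCCC[C@@H](O[Si](C)(C)C(C)(C)C)[C@@H](CO[Si](C)(C)C(C)(C)C)C(=O)OC | intermediate
22 | methyl (2R,3R)-3-[(tert-butyldimethylsilyl)oxy]-2-{[(tert-butyldimethylsilyl)oxy]methyl}-6-hydroxyhexanoate | OCCC[C@@H](O[Si](C)(C)C(C)(C)C)[C@@H](CO[Si](C)(C)C(C)(C)C)C(=O)OC | intermediate
23 | methyl (2R,3R)-3-[(tert-butyldimethylsilyl)oxy]-2-{[(tert-butyldimethylsilyl)oxy]methyl}-6-iodohexanoate | ICCC[C@@H](O[Si](C)(C)C(C)(C)C)[C@@H](CO[Si](C)(C)C(C)(C)C)C(=O)OC | intermediate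
24 | {(4R,5R)-4-[(tert-butyldimethylsilyl)oxy]-5-{[(tert-butyldimethylsilyl)oxy]methyl}-6-methoxy-6-oxohexyl}triphenylphosphonium iodide | [I-].c1ccccc1[P+](c1ccccc1)(c1ccccc1)CCC[C@@H](O[Si](C)(C)C(C)(C)C)[C@@H](CO[Si](C)(C)C(C)(C)C)C(=O)OC | intermediate
25 | triphenylphosphonium ylide of 24 | c1ccccc1P(c1ccccc1)(c1ccccc1)=CCC[C@@H](O[Si](C)(C)C(C)(C)C)[C@@H](CO[Si](C)(C)C(C)(C)C)C(=O)OC | intermediate
26 | methyl (2R,3R,6Z,8R)-9-[(2R,3R)-3-acetyl-2-methyloxiran-2-yl]-3-[(tert-butyldimethylsilyl)oxy]-2-{[(tert-butyldimethylsilyl)oxy]methyl}-8-methylnon-6-enoate | CC(=O)[C@@H]1O[C@]1(C)C[C@@H](C)/C=C\CC[C@@H](O[Si](C)(C)C(C)(C)C)[C@@H](CO[Si](C)(C)C(C)(C)C)C(=O)OC | intermediate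
27 | methyl (2R,3R,8S)-9-[(2R,3R)-3-acetyl-2-methyloxiran-2-yl]-3-[(tert-butyldimethylsilyl)oxy]-2-{[(tert-butyldimethylsilyl)oxy]methyl}-8-methylnonanoate | CC(=O)[C@@H]1O[C@]1(C)C[C@@H](C)CCCC[C@@H](O[Si](C)(C)C(C)(C)C)[C@@H](CO[Si](C)(C)C(C)(C)C)C(=O)OC | intermediate
28 | trimethyl phosphonoacetate | COC(=O)CP(=O)(OC)OC | starting material
29 | sodium salt of trimethyl phosphonoacetate (carbanion) | [Na+].COC(=O)[CH-]P(=O)(OC)OC | intermediate
30 | methyl (2R,3R,8S)-3-[(tert-butyldimethylsilyl)oxy]-2-{[(tert-butyldimethylsilyl)oxy]methyl}-9-{(2R,3S)-3-[(2E)-4-methoxy-4-oxobut-2-en-2-yl]-2-methyloxiran-2-yl}-8-methylnonanoate | C/C(=C\C(=O)OC)[C@@H]1O[C@]1(C)C[C@@H](C)CCCC[C@@H](O[Si](C)(C)C(C)(C)C)[C@@H](CO[Si](C)(C)C(C)(C)C)C(=O)OC | intermediate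
31 | methyl (2R,3R,8S)-3-hydroxy-2-(hydroxymethyl)-9-{(2R,3S)-3-[(2E)-4-methoxy-4-oxobut-2-en-2-yl]-2-methyloxiran-2-yl}-8-methylnonanoate | C/C(=C\C(=O)OC)[C@@H]1O[C@]1(C)C[C@@H](C)CCCC[C@@H](O)[C@@H](CO)C(=O)OC | intermediate
32 | (2E)-3-{(2S,3R)-3-[(2S,7R,8R)-8-carboxy-7,9-dihydroxy-2-methylnonyl]-3-methyloxiran-2-yl}but-2-enoic acid (CNP0468463.1) | C/C(=C\C(=O)O)[C@@H]1O[C@]1(C)C[C@@H](C)CCCC[C@@H](O)[C@@H](CO)C(=O)O | target

Total step count: 21. Longest linear sequence: 14 steps (steps 1 to 9, then 17 to 21, from (R)-pulegone); the C9–C13 branch takes 7 steps (10 to 16) before the coupling.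

Steps most likely to fail

1. Step 12 (hydroxymethylation of the dianion). Monomeric formaldehyde may oligomerise on the dianion or react more than once, and the aldolate may revert on warming, so conversion and anti selectivity could both be eroded. The fallback sets out from 18: the same dianion 19 is alkylated, in an SN2 process that cannot revert, with 4-methoxybenzyl chloromethyl ether. This should give methyl (2R,3R)-6-(benzyloxy)-3-hydroxy-2-{[(4-methoxybenzyl)oxy]methyl}hexanoate F1 with the usual anti selectivity of Fráter–Seebach alkylations. DDQ in CH2Cl2/pH 7 buffer then removes the 4-methoxybenzyl group in the presence of the benzyl ether, and the route is rejoined at 20.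

2. Step 17 (fragment coupling). The basic ylide may not discriminate fully between the aldehyde and the activated methyl ketone, may enolise the aldehyde and so epimerise the methyl-bearing carbon next to it, or may be consumed by acylation on its own ester. The fallback sets out from alcohol 22 and replaces the ylide by a sulfonyl carbanion generated in the presence of the aldehyde.
 - Mitsunobu thioetherification (1-phenyl-1H-tetrazole-5-thiol, PPh3, diisopropyl azodicarboxylate, THF) gives methyl (2R,3R)-3-[(tert-butyldimethylsilyl)oxy]-2-{[(tert-butyldimethylsilyl)oxy]methyl}-6-[(1-phenyl-1H-tetrazol-5-yl)sulfanyl]hexanoate F2.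
 - Oxidation ((NH4)6Mo7O24 cat., H2O2, EtOH) gives methyl (2R,3R)-3-[(tert-butyldimethylsilyl)oxy]-2-{[(tert-butyldimethylsilyl)oxy]methyl}-6-[(1-phenyl-1H-tetrazol-5-yl)sulfonyl]hexanoate F3.
 - Julia–Kocienski olefination, with KN(SiMe3)2 added to a mixture of F3 and 13 in THF at −78 °C, should give mainly methyl (2R,3R,6E,8R)-9-[(2R,3R)-3-acetyl-2-methyloxiran-2-yl]-3-[(tert-butyldimethylsilyl)oxy]-2-{[(tert-butyldimethylsilyl)oxy]methyl}-8-methylnon-6-enoate F4.
 - The alkene geometry is again irrelevant, and hydrogenation under the conditions of step 18 brings the route back at 27.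

3. Step 19 (olefination of the methyl ketone). Control of alkene geometry may be poor when the phosphonate carbanion adds to the α-oxygenated ketone, and the basic reagent may enolise the methyl ketone instead of adding to it. The fallback sets out from 27 and uses a different olefination, a base-free Wittig reaction with the stabilised phosphorane methyl (triphenylphosphoranylidene)acetate in toluene at 90 °C. This neutral reagent cannot enolise the ketone, and with α-oxygenated methyl ketones it is expected to place the oxygenated substituent trans to the ester. It returns to the route directly at 30 and forms no compound outside the list (F0).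

Further compounds
F1 | step 12 | methyl (2R,3R)-6-(benzyloxy)-3-hydroxy-2-{[(4-methoxybenzyl)oxy]methyl}hexanoate | c1ccccc1COCCC[C@@H](O)[C@@H](COCc1ccc(OC)cc1)C(=O)OC
F2 | step 17 | methyl (2R,3R)-3-[(tert-butyldimethylsilyl)oxy]-2-{[(tert-butyldimethylsilyl)oxy]methyl}-6-[(1-phenyl-1H-tetrazol-5-yl)sulfanyl]hexanoate | c1ccccc1n2nnnc2SCCC[C@@H](O[Si](C)(C)C(C)(C)C)[C@@H](CO[Si](C)(C)C(C)(C)C)C(=O)OC
F3 | step 17 | methyl (2R,3R)-3-[(tert-butyldimethylsilyl)oxy]-2-{[(tert-butyldimethylsilyl)oxy]methyl}-6-[(1-phenyl-1H-tetrazol-5-yl)sulfonyl]hexanoate | c1ccccc1n2nnnc2S(=O)(=O)CCC[C@@H](O[Si](C)(C)C(C)(C)C)[C@@H](CO[Si](C)(C)C(C)(C)C)C(=O)OC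
F4 | step 17 | methyl (2R,3R,6E,8R)-9-[(2R,3R)-3-acetyl-2-methyloxiran-2-yl]-3-[(tert-butyldimethylsilyl)oxy]-2-{[(tert-butyldimethylsilyl)oxy]methyl}-8-methylnon-6-enoate | CC(=O)[C@@H]1O[C@]1(C)C[C@@H](C)/C=C/CC[C@@H](O[Si](C)(C)C(C)(C)C)[C@@H](CO[Si](C)(C)C(C)(C)C)C(=O)OC
F0 | step 19 | none | none
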